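The runs were generated by integration with constants of no real substance; noise was put on by code.

Two questions stand for this flask, both rates taken at 50% conversion of J, so the first count is how many half-lives of J lie before that point.

| flask | J | E | Z | remark |
|---|---|---|---|---|
| maple | 1.5 M | 3 M | 30 mM | the very flask that is asked about, followed so far |
| larch | 1.5 M | 3 M | 60 mM | run made earlier |
| flask | 1.5 M | 3.00 M | 30 mM |  |

- maple (time / min: D / %): 1.00: 2; 2.00: 0; 3.00: 3; 4.00: 3; 5.00: 3; 6.00: 7
- larch (time / min: D / %): 4.00: 10; 8.00: 15; 10.0: 18; 15.0: 24; 20.0: 29

(readings scatter by 2 percentage points)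

- apparent order in E when 50% of the J are converted (percent change of the rate of making D for one percent more E charged)
- factor on the rate of making D when 50% of the J are converted if Z is charged twice over

- no earlier run changes the charge of E; that part of a forecast is a guess

The reckoning below rests on the larch reading at 20.0 min: shifted by 2 percentage points, it moves the half-life below between 74.7 min and 88.1 min. The scatter on the maple reading at 6.00 min is 28.6% of that reading, more than the 6.90% on the larch reading, so the maple reading is not used. The ratio of the Z charges enters in full, while the E charge is the same in both runs.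

half-life = ln(2) × 20.0 min ÷ 0.342 × 60 mM ÷ 30 mM = 81.0 min

This is my reckoned half-life of J in this flask, the time for J to halve under an assumed pseudo-first-order loss scaling with [Z]. On larch at 4.00 min it gives 6.62%, and the reading of 10% stands higher than that, so the larch readings of D slow along that run and one half-life is an early figure for 50%. With rate scaling with [Z], this reckoning puts the factor on Z at 2; for E it offers no number.

The forecast gives 0.8 for the order in E and 2.2 for the factor on Z, the second higher than the 2 of my reckoning: "Order in E is untested."

    E + Z ⇌ Q (K = 35.0 M⁻¹, k = 0.00980 M⁻¹ s⁻¹)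
    L ⇌ Z + D (K = 1.50 M, k = 0.0440 s⁻¹)
    Q → Z + X (k = 0.0330 s⁻¹)
    J + Z ⇌ L (K = 0.660 M⁻¹, k = 0.0220 M⁻¹ s⁻¹)

The flask gives −0.34 for the order in E and 10.7 for the factor on Z.  The flask reaches 50% conversion after 4.40 h, 3.26 of the reckoned half-lives rather than one, and at that moment it makes D at 2.63 × 10⁻⁵ M min⁻¹.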